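The constants were chosen freely; the flask was simulated.

Read both flasks at 40 h, and until then watch the dissolved starting material.

    starting material → ring (k1 = 0.029 h⁻¹, Ea1 = 103 kJ mol⁻¹)
    2 starting material → open dimer (k2 = 0.028 M⁻¹ h⁻¹, Ea2 = 89.0 kJ mol⁻¹)
    starting material + open dimer → open trimer (k3 = 6.0 × 10⁻⁴ M⁻¹ h⁻¹, Ea3 = 71.0 kJ mol⁻¹)
    solid substrate ⇌ starting material, rate k4*(cs4 - [starting material]) while solid is left; crystals form when [starting material] > cs4 (cs4 = 2.6 M, k4 = 0.041 h⁻¹)
    ring ⇌ isomer of the product (K5 = 2.3, k5 = 0.16 h⁻¹, Ea5 = 88.0 kJ mol⁻¹, ΔH5 = −2.00 kJ mol⁻¹)
    crystals ⇌ ring, rate k6*(cs6 - [ring]) while solid is left; crystals form when [ring] > cs6 (cs6 = 2.4 M, k6 = 9.5 h⁻¹)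
    (constants at 20 °C)

| flask | solid substrate | temperature | time |
|---|---|---|---|
| autumn | 3.0 M | 20 °C | 40 h |
| summer | 3.0 M | 0 °C | 40 h |

- the flask that comes out highest in share of ring in all that became ring or open dimer or open trimer or isomer of the product, or "all alike" when all lie within 1.5 percentage points (autumn / summer / all alike)
- share of ring in all that became ring or open dimer or open trimer or isomer of the product, autumn
- share of ring in all that became ring or open dimer or open trimer or isomer of the product, summer

- a species is counted by the solid substrate in it: one open dimer counts as two
- a species is counted by the solid substrate in it: one open trimer counts as three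
- amounts and yields of ring count crystals too
- two of one species on the left: rate k times its square, two consumed each time
- given per volume of solution although it is solid: solid substrate, crystals
- the constants hold at 20 °C; other temperatures follow from the activation energies and enthalpies
- at the start none of the solid substrate is in solution
- what has only dissolved of solid substrate counts as not reacted

Autumn and summer hold the same charge and differ in temperature. The steps to ring and open dimer use up dissolved starting material, and the step to open dimer goes with its square. So you need the level of dissolved starting material in each flask.

Divide the rate constant of the step to ring by twice that of the step to open dimer. In autumn this gives: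

crossover = 0.518 M

This is the crossover level, the dissolved starting material at which both steps use it equally fast. The level divided by the crossover is a selectivity factor, and the part going to ring is one over one plus that factor.

In autumn, take supply as balancing the loss to ring and open dimer at a steady level while solid lasts:

level = 0.890 M
part to ring = 36.8 %

Autumn's ring relaxes with its isomer with a half-life of 3.02 h, far shorter than the run. Ring in autumn is therefore reckoned at its equilibrium share, plus an excess of fresh ring:

ring kept = 37.9 %
autumn share = 13.9 %

In summer the constants of the steps to ring and open dimer fall to 0.00131 h⁻¹ and 0.00193 M⁻¹ h⁻¹, so the crossover drops to 0.340 M. The dissolution coefficient carries no activation energy and stays 0.041 h⁻¹. Summer's loss constant at the end level 2.10 M is 0.00941 h⁻¹, less than the dissolution coefficient, so the level climbs throughout. Take the rise as a straight ramp: the level weighted by turnover is then 2/3 of the end level: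

weighted level = 1.40 M
part to ring = 19.6 %

Summer's relaxation half-life of 43.2 h exceeds the run. Ring made on the ramp is on average a third of the run old, so forward loss is enough:

ring kept = 85.9 %
summer share = 16.8 %

I put summer ahead by 2.9 percentage points against a margin of 1.5 points, whereas the forecast gives 16 % for autumn, 16 % for summer and all alike, saying the higher level “largely cancels the cold's benefit”.

The flasks give 15.4 % in autumn and 16.0 % in summer, so the answer is all alike. Autumn holds 28.2 % of its charge as starting material at 20.0 h, which is 0.847 M, or 1.64 times its crossover level. A repeat of summer at −25 °C has a crossover of 0.183 M. With the same weighted level, the part to ring in that flask is 11.6 %. That flask ends with 69.7 % as starting material and a ring share of 10.3 %.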